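## Retrosynthetic overview

- 15-Keto-PGF2α ⇐ PGF2α (mixture of C15 epimers) by oxidation of the allylic 15-OH only; PGF2α ⇐ PGE2 methyl ester by 9-ketone reduction and saponification.
- PGE2 methyl ester ⇐ racemic 8-epi-9,11-endoperoxide by a chiral-base Kornblum–DeLaMare opening (sets the absolute configuration, makes C9 a ketone) and C8 epimerisation.
- Endoperoxide ⇐ racemic 15-hydroperoxy tetraenoate by one peroxyl-radical cascade with O2: the 1,2-dioxolane ring forms first (O–C9), then the cyclopentane ring (C8–C12), then O2 is captured at C15.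
- Hydroperoxide ⇐ arachidonic acid by internal peracid epoxidation of the 14,15-alkene, epoxide-to-dienol isomerisation and OH-to-OOH exchange.

Assumption: fermentation-derived arachidonic acid counts as a cheap commercial starting material; every intermediate from the epoxide to the endoperoxide is racemic and is named and drawn as the enantiomer that leads to the target; the sense of induction of the step 5 catalyst is taken by analogy, and its pseudoenantiomer (hydroquinine 1,4-phthalazinediyl diether, C48H54N6O4) is used if the first run shows the opposite sense.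

## Route

Step 1
Reactants: 1 arachidonic acid
Product: 5 methyl (5Z,8Z,11Z)-14,15-epoxyicosa-5,8,11-trienoate (racemic cis-epoxide), via arachidonoyl imidazolide 2 (not isolated), via peroxyarachidonic acid 3 (not isolated), via 14,15-epoxy acid 4 (not isolated)
Conditions: 1,1'-carbonyldiimidazole, CH2Cl2, 25 °C; then anhydrous H2O2 in Et2O, cat. LiC3H3N2 (lithium imidazolide), 0 → 25 °C; then Me3SiCHN2, MeOH–toluene, 0 °C
Reagents that add atoms: hydrogen peroxide, OO; (trimethylsilyl)diazomethane, C[Si](C)(C)C=[N+]=[N-]
Why: Intramolecular Prilezhaev epoxidation: the peroxy acid generated at C1 can deliver oxygen through an unstrained macrocyclic transition state only to the remote 14,15-alkene, giving the cis-epoxide stereospecifically from the Z-alkene (racemic, and C15 is later destroyed), and the acid is then O-methylated in the same flask.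

Step 2
Reactants: 5 methyl (5Z,8Z,11Z)-14,15-epoxyicosa-5,8,11-trienoate
Product: 6 methyl (5Z,8Z,11Z,13E)-15-hydroxyicosa-5,8,11,13-tetraenoate (racemic)
Conditions: BrMgN(i-Pr)(c-C6H11) (3 equiv, from EtMgBr and i-PrNH(c-C6H11)), THF, 0 → 25 °C; H2O quench
Reagents that add atoms: none
Why: Base-mediated epoxide-to-allylic-alcohol isomerisation (syn β-elimination): the hindered magnesium amide, which spares the ester, removes the C13 hydrogen that is allylic to the 11,12-alkene and opens the C14–O bond, giving the conjugated 11Z,13E-dienol with the racemic C15 carbinol carried over from the epoxide.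

Step 3
Reactants: 6 methyl (5Z,8Z,11Z,13E)-15-hydroxyicosa-5,8,11,13-tetraenoate
Product: 8 methyl (5Z,8Z,11Z,13E)-15-hydroperoxyicosa-5,8,11,13-tetraenoate (racemic), via 15-methanesulfonate 7 (not isolated)
Conditions: MsCl, Et3N, CH2Cl2, −65 °C; then anhydrous H2O2, Et2O, −110 → −78 °C
Reagents that add atoms: hydrogen peroxide, OO
Why: Nucleophilic substitution of an ionisable dienylic sulfonate by H2O2 (SN1-type perhydrolysis at very low temperature): the hydroperoxide forms at C15, and any allylically transposed 11-hydroperoxide is equally useful because both give the same pentadienyl peroxyl system in step 4, so no stereocontrol is needed here.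

Step 4
Reactants: 8 methyl (5Z,8Z,11Z,13E)-15-hydroperoxyicosa-5,8,11,13-tetraenoate
Product: 11 methyl (5Z,13E)-9α,11α-epidioxy-15-hydroxy-8-epi-prosta-5,13-dienoate (8S,9S,11R,12R shown; racemic; both C15 epimers), via methyl 11-hydroperoxy tetraenoate 9 (not isolated), via 15-hydroperoxy endoperoxide 10 (not isolated)
Conditions: t-BuON=NOt-Bu (10 mol%), O2 (5% in N2, 1 atm), benzene (5 mM), 37 °C; then Me2S, MeOH, 0 °C
Reagents that add atoms: dioxygen, O=O
Why: Peroxyl radical chain cascade (autoxidative 5-exo/5-exo bicyclisation): the 15-peroxyl radical from 8 transposes by β-fragmentation and O2 re-addition to the 11-peroxyl radical of 9, which adds 5-exo to C9 to give the cis-3,5-disubstituted dioxolane (C9 cis to C11), the C8 radical then adds 5-exo to C12 with both chains exo, that is trans to the peroxide bridge (the known kinetic outcome, correct at C12 and epimeric at C8, which is mended in step 5), the allyl radical takes O2 at C15 to leave the 13E-alkene, and Me2S reduces only the hydroperoxide.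

Step 5
Reactants: 11 methyl (5Z,13E)-9α,11α-epidioxy-15-hydroxy-8-epi-prosta-5,13-dienoate (racemic)
Product: 13 PGE2 methyl ester together with its C15 epimer (8R,11R,12R), via 8-iso-PGE2 methyl ester 12 (not isolated)
Conditions: hydroquinidine 1,4-phthalazinediyl diether, C48H54N6O4 (20 mol%), toluene, −20 → 0 °C; then KOAc (CH3CO2K), MeOH, 25 °C
Reagents that add atoms: none
Why: Proposed new method: a chiral tertiary-amine base should effect the Kornblum–DeLaMare rearrangement of racemic 11 as a regiodivergent resolution, removing the bridgehead hydrogen of one local handedness, which is H9 in the enantiomer shown (giving 9-ketone 12 with C11 and C12 untouched) and H11 in its mirror image (giving an 11-keto-9-hydroxy isomer that is removed by chromatography), the closest known reaction being the cinchona-amine-catalysed enantioselective Kornblum–DeLaMare desymmetrisation of meso bicyclic endoperoxides, after which KOAc equilibrates C8 through the enol to the favoured trans-2,3-disubstituted cyclopentanone.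

Step 6
Reactants: 13 PGE2 methyl ester together with its C15 epimer
Product: 15 PGF2α together with its C15 epimer (8R,9S,11R,12R), via PGF2α methyl ester 14 (not isolated)
Conditions: LiBH(s-Bu)3 (4 equiv), THF, −78 °C; then LiOH, H2O–THF, 25 °C; HCl to pH 4
Reagents that add atoms: lithium hydroxide, [Li+].[OH-]
Why: Diastereoselective hydride reduction followed by ester saponification: the bulky borohydride attacks the C9 ketone from the β face, away from the α-chain at C8, giving the 9α (9S) alcohol cis to that chain, and hydroxide then cleaves the methyl ester without touching any stereocentre.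

Step 7
Reactants: 15 PGF2α together with its C15 epimer
Product: 16 15-keto-PGF2α, (5Z,13E)-9α,11α-dihydroxy-15-oxoprosta-5,13-dienoic acid (8R,9S,11R,12R)
Conditions: DDQ (1.5 equiv), 1,4-dioxane, 25 °C
Reagents that add atoms: none
Why: Chemoselective quinone dehydrogenation of an allylic alcohol (hydride abstraction by DDQ): only the C15 carbinol, activated by the 13,14-alkene, is oxidised, so both C15 epimers converge on the enone while the 9- and 11-hydroxyls and the four ring stereocentres are unchanged.

## Compound list

1 | arachidonic acid, (5Z,8Z,11Z,14Z)-icosa-5,8,11,14-tetraenoic acid | CCCCC/C=C\C/C=C\C/C=C\C/C=C\CCCC(=O)O | starting material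
2 | arachidonoyl imidazolide, 1-[(5Z,8Z,11Z,14Z)-icosa-5,8,11,14-tetraenoyl]imidazole | CCCCC/C=C\C/C=C\C/C=C\C/C=C\CCCC(=O)n1ccnc1 | intermediate
3 | peroxyarachidonic acid, (5Z,8Z,11Z,14Z)-icosa-5,8,11,14-tetraeneperoxoic acid | CCCCC/C=C\C/C=C\C/C=C\C/C=C\CCCC(=O)OO | intermediate
4 | (5Z,8Z,11Z)-14,15-epoxyicosa-5,8,11-trienoic acid, cis-epoxide, racemic (14R,15S shown) | CCCCC[C@@H]1O[C@@H]1C/C=C\C/C=C\C/C=C\CCCC(=O)O | intermediate
5 | methyl (5Z,8Z,11Z)-14,15-epoxyicosa-5,8,11-trienoate, cis-epoxide, racemic (14R,15S shown) | CCCCC[C@@H]1O[C@@H]1C/C=C\C/C=C\C/C=C\CCCC(=O)OC | intermediate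
6 | methyl (5Z,8Z,11Z,13E)-15-hydroxyicosa-5,8,11,13-tetraenoate, racemic | CCCCCC(O)/C=C/C=C\C/C=C\C/C=C\CCCC(=O)OC | intermediate
7 | methyl (5Z,8Z,11Z,13E)-15-(methanesulfonyloxy)icosa-5,8,11,13-tetraenoate, racemic | CCCCCC(OS(C)(=O)=O)/C=C/C=C\C/C=C\C/C=C\CCCC(=O)OC | intermediate
8 | methyl (5Z,8Z,11Z,13E)-15-hydroperoxyicosa-5,8,11,13-tetraenoate, racemic | CCCCCC(OO)/C=C/C=C\C/C=C\C/C=C\CCCC(=O)OC | intermediate
9 | methyl (5Z,8Z,12E,14E)-11-hydroperoxyicosa-5,8,12,14-tetraenoate, racemic (11R shown; the 14Z isomer behaves alike) | CCCCC/C=C/C=C/[C@H](OO)C/C=C\C/C=C\CCCC(=O)OC | intermediate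
10 | methyl (5Z,13E)-9α,11α-epidioxy-15-hydroperoxy-8-epi-prosta-5,13-dienoate, racemic (8S,9S,11R,12R shown), both C15 epimers | CCCCCC(OO)/C=C/[C@@H]1[C@H](C/C=C\CCCC(=O)OC)[C@@H]2C[C@H]1OO2 | intermediate
11 | methyl (5Z,13E)-9α,11α-epidioxy-15-hydroxy-8-epi-prosta-5,13-dienoate, racemic (8S,9S,11R,12R shown), both C15 epimers | CCCCCC(O)/C=C/[C@@H]1[C@H](C/C=C\CCCC(=O)OC)[C@@H]2C[C@H]1OO2 | intermediate
12 | 8-iso-PGE2 methyl ester, methyl (5Z,13E)-11α,15-dihydroxy-9-oxo-8-epi-prosta-5,13-dienoate (8S,11R,12R), both C15 epimers | CCCCCC(O)/C=C/[C@@H]1[C@H](C/C=C\CCCC(=O)OC)C(=O)C[C@H]1O | intermediate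
13 | PGE2 methyl ester, methyl (5Z,13E)-11α,15-dihydroxy-9-oxoprosta-5,13-dienoate (8R,11R,12R), both C15 epimers | CCCCCC(O)/C=C/[C@@H]1[C@@H](C/C=C\CCCC(=O)OC)C(=O)C[C@H]1O | intermediate
14 | PGF2α methyl ester, methyl (5Z,13E)-9α,11α,15-trihydroxyprosta-5,13-dienoate (8R,9S,11R,12R), both C15 epimers | CCCCCC(O)/C=C/[C@@H]1[C@@H](C/C=C\CCCC(=O)OC)[C@@H](O)C[C@H]1O | intermediate
15 | PGF2α, (5Z,13E)-9α,11α,15-trihydroxyprosta-5,13-dienoic acid (8R,9S,11R,12R), both C15 epimers | CCCCCC(O)/C=C/[C@@H]1[C@@H](C/C=C\CCCC(=O)O)[C@@H](O)C[C@H]1O | intermediate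
16 | 15-keto-PGF2α, (5Z,13E)-9α,11α-dihydroxy-15-oxoprosta-5,13-dienoic acid (8R,9S,11R,12R) | CCCCCC(=O)/C=C/[C@@H]1[C@@H](C/C=C\CCCC(=O)O)[C@@H](O)C[C@H]1O | target

## Step count and risks

Total step count: 7. Longest linear sequence: 7 (fully linear from 1).

The three steps most likely to fail:

**Step 5 (highest risk).** The chiral base may not discriminate the two bridgehead hydrogens well enough, so that 13 is formed with low enantiomeric purity, and the β-ketol can dehydrate under base. The fallback sets out from 11 and gives up catalyst control in favour of a classical resolution. Racemic 11 is opened with the achiral base Et3N in CH2Cl2 and equilibrated with KOAc in MeOH to give 13 as the racemate. Steps 6 and 7 are run unchanged to give racemic 16. The racemic acid is then crystallised with 1-phenylethylamine (enantiomer chosen to precipitate the 8R,9S,11R,12R acid) as the 1-phenylethylammonium salt of 15-keto-PGF2α F1, and acidification of the less soluble salt returns to the route at 16.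

**Step 4.** The C8 radical can be trapped by O2 before it closes onto C12, and the transposition of the 15-peroxyl to the 11-peroxyl radical may be inefficient, so the bicyclic endoperoxide may be a minor product among monocyclic and serial cyclic peroxides. The fallback sets out from 9, which accompanies 8 in the step 3 product and is separated from it by normal-phase HPLC. The first ring is closed by a polar reaction instead of a radical one: Hg(OAc)2 in CH2Cl2 effects cycloperoxymercuration of the 8,9-alkene to give the cis-dioxolane organomercurial methyl 8-(acetoxymercurio)-9,11-epidioxyicosa-5,12,14-trienoate F2. Slow addition of NaBH4 under 5% O2 at −20 °C then generates the C8 radical, which closes onto C12 and is oxygenated at C15, the borohydride reducing the new hydroperoxide. This comes back to the route at 11.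

**Step 3.** The dienylic methanesulfonate may eliminate or decompose before H2O2 captures it. The fallback sets out from 1 and replaces the three-step directed sequence by direct radical C–H oxygenation. Compound 1 is methylated with Me3SiCHN2 to methyl arachidonate F3, which is autoxidised to low conversion (O2, t-BuON=NOt-Bu, α-tocopherol as hydrogen donor, 37 °C). Normal-phase HPLC of the regioisomeric hydroperoxides gives the 15-hydroperoxide, which is 8, where the route is rejoined; recovered F3 is recycled.

## Further compounds

F1 | step 5 | 1-phenylethylammonium salt of 15-keto-PGF2α (8R,9S,11R,12R), amine drawn without its configuration | CCCCCC(=O)/C=C/[C@@H]1[C@@H](C/C=C\CCCC(=O)[O-])[C@@H](O)C[C@H]1O.CC([NH3+])c1ccccc1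
F2 | step 4 | methyl (5Z,12E,14E)-8-(acetoxymercurio)-9,11-epidioxyicosa-5,12,14-trienoate, cis-dioxolane (9S,11R shown; racemic; C8 not specified because it is lost on demercuration) | CCCCC/C=C/C=C/[C@H]1C[C@H](OO1)C([Hg]OC(C)=O)C/C=C\CCCC(=O)OC
F3 | step 3 | methyl arachidonate, methyl (5Z,8Z,11Z,14Z)-icosa-5,8,11,14-tetraenoate | CCCCC/C=C\C/C=C\C/C=C\C/C=C\CCCC(=O)OC
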